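**Plan**
Numbering (drimane type): ring A = C1–C5 and C10 (C3 carbinol, C4 CMe2). Ring B = C5–C10 (C5=C6, C8 CHMe, C9 quaternary, C10–H). C11 = OCH2.
Retrosynthetic cuts, in order: O–C11 (ether to isofraxidin), then one C4–CH3 (deconjugative methylation, which also moves the alkene from C4=C5 to C5=C6). Last, C1–C10, C4–C5 and C9–C11 are cut in one operation, leaving (S)-3,4-dimethylcyclohex-2-enone, a five-carbon vinyl ketone and a vinyl nucleophile.
Enabling feature: the C3 oxygen is 1,3 to C5 through C4 and 1,5 to C5 through C2–C1–C10. A C5=C6 alkene beside the C4 gem-dimethyl carbon is the mark of a methylated C4=C5–C3=O enone, so ring A is a Robinson unit. C10 lies between C5 and quaternary C9, so the enolate it needs is exactly the one that conjugate addition at C9 sets free.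
Forward: ring B first (steps 1–4), ring A fused on in one flask (step 7), then C4 methyl, C3 carbinol, vinyl to CH2OH, aryl ether, desilylation.
Stereochemistry: C8 comes from an enamine catalyst (step 1). C9 and C10 are relayed from C8 in step 7. C3 comes from equatorial hydride delivery to the ring A chair (step 9).

Key step: step 7

Assumption: ring A of 15 is taken as the chair with H-10 axial (C9 equatorial), which makes the 3β-hydroxyl of the target axial; isofraxidin (21) is bought.

**Step 1**
Reactants: 1 propanal; 2 but-3-en-2-one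
Product: 3 (S)-2-methyl-5-oxohexanal
Conditions: (R)-2-[diphenyl(trimethylsilyloxy)methyl]pyrrolidine (5 mol %), ethyl 3,4-dihydroxybenzoate (20 mol %), neat, 4 °C
Reagents that add atoms: none
Why: Enamine-catalysed asymmetric Michael addition of an aldehyde to a vinyl ketone; the diphenyl(silyloxy)methyl group of the (R)-catalyst shields one face of the E-enamine, so bond formation on the open face should set the future C8 as S.

**Step 2**
Reactants: 3 (S)-2-methyl-5-oxohexanal
Product: 4 (S)-4-methylcyclohex-2-en-1-one
Conditions: LiOH (0.2 equiv), i-PrOH, rt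
Reagents that add atoms: none
Why: Intramolecular aldol condensation of the methyl ketone onto the aldehyde, run with a mild base for a short time so that the tertiary centre next to the aldehyde is not epimerised before ring closure.

**Step 3**
Reactants: 4 (S)-4-methylcyclohex-2-en-1-one
Product: 5 [(3R,4S)-3,4-dimethylcyclohex-1-en-1-yl]oxy(trimethyl)silane
Conditions: MeMgBr, CuBr·SMe2 (10 mol %), Me3SiCl, DMPU, THF, −78 °C
Reagents that add atoms: methylmagnesium bromide C[Mg]Br; chlorotrimethylsilane C[Si](C)(C)Cl
Why: Copper-catalysed conjugate addition of a Grignard reagent with silyl trapping; methyl enters anti to the C8 methyl group, this new centre is flattened again in step 4, and the silyl enol ether fixes the site of dehydrogenation.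

**Step 4**
Reactants: 5 [(3R,4S)-3,4-dimethylcyclohex-1-en-1-yl]oxy(trimethyl)silane
Product: 6 (S)-3,4-dimethylcyclohex-2-en-1-one
Conditions: Pd(OAc)2 (10 mol %), O2 (1 atm), DMSO, 25 °C
Reagents that add atoms: none
Why: Aerobic Saegusa–Ito oxidation; the oxo-π-allyl complex of divalent palladium formed at C10 can lose only the C9 hydride, so the alkene is placed at C9=C10 and C8 is untouched.

**Step 5**
Reactants: 7 (1-bromovinyl)trimethylsilane; 1 propanal
Product: 9 2-(trimethylsilyl)pent-1-en-3-ol, via 1-(trimethylsilyl)vinylmagnesium bromide 8 (not isolated)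
Conditions: Mg turnings, THF, reflux; then 1, 0 °C; aqueous work-up
Reagents that add atoms: none
Why: Grignard addition to an aldehyde; the carbinol centre formed is racemic and is removed in step 6.

**Step 6**
Reactants: 9 2-(trimethylsilyl)pent-1-en-3-ol
Product: 10 2-(trimethylsilyl)pent-1-en-3-one
Conditions: Dess–Martin periodinane, CH2Cl2, 0 °C; used at once
Reagents that add atoms: none
Why: Dess–Martin oxidation of an allylic alcohol under non-aqueous, nearly neutral conditions, which spares the C–Si bond and the polymerisable enone.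

**Step 7**
Reactants: 6 (S)-3,4-dimethylcyclohex-2-en-1-one; 10 2-(trimethylsilyl)pent-1-en-3-one
Product: 14 (4aS,5R,6S)-1,5,6-trimethyl-5-vinyl-4,4a,5,6,7,8-hexahydronaphthalen-2(3H)-one, via bromomagnesium enolate 11 (not isolated), via silyl diketone 12 (not isolated), via 1,5-diketone 13 (not isolated)
Conditions: CH2=CHMgBr (2.0 equiv), CuBr·SMe2 (1.0 equiv), THF, −78 → −40 °C; 10 (1.5 equiv), −78 → −20 °C; then NaOMe, MeOH, same flask, 0 → 65 °C
Reagents that add atoms: vinylmagnesium bromide C=C[Mg]Br
Why: The divinylcuprate adds 1,4 to 6 at C9 and frees the C5–C10 enolate 11, which adds to the CH2 terminus of 10 (C1–C10 bond) to give 12 once methanol is added; methoxide strips silicon (13) and the C4 enolate of the ethyl ketone closes onto the C5 carbonyl (C4–C5 bond), water being lost by E1cB elimination. The closest known reaction type is the conjugate addition–Robinson annulation of cuprate-derived cyclohexanone enolates with α-silyl vinyl ketones, in which silicon stabilises the first-formed enolate so that the acceptor is not polymerised and the ring enolate is not equilibrated. Ring A closes in the 6-(enolendo)-exo-trig mode. C9: A(1,2) strain against the C9 methyl group holds the C8 methyl group pseudoaxial, and axial attack anti to it puts vinyl on the α face, trans to the C8 methyl group, so the two methyl groups end up cis. C10: this centre is α to C5=O in 12 and 13 and γ to C3=O in 14, so methoxide equilibrates it to the isomer with C1 equatorial on ring B, cis to the equatorial C8 methyl group, that is 10α-H. The step needs 1,4- over 1,2-addition (secured by copper), reaction at C10 and not C6 (secured by the aprotic, regiospecific formation of 11 and the fast silyl-activated acceptor), and closure of C4 on C5 rather than C6 on C3 (the bridged ketol forms reversibly and only the fused one can dehydrate into conjugation).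

**Step 8**
Reactants: 14 (4aS,5R,6S)-1,5,6-trimethyl-5-vinyl-4,4a,5,6,7,8-hexahydronaphthalen-2(3H)-one
Product: 15 (4aS,5R,6S)-1,1,5,6-tetramethyl-5-vinyl-3,4,4a,5,6,7-hexahydronaphthalen-2(1H)-one
Conditions: t-BuOK (1.3 equiv), t-BuOH–THF, rt; MeI (1.5 equiv)
Reagents that add atoms: iodomethane CI
Why: Deconjugative α-alkylation of an enone; t-BuOK removes a C6 proton to give the heteroannular dienolate, which is methylated at C4, building the gem-dimethyl carbon and leaving the alkene at C5=C6, while the hindered C10–H next to C9 stays in place and no stereocentre is formed.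

**Step 9**
Reactants: 15 (4aS,5R,6S)-1,1,5,6-tetramethyl-5-vinyl-3,4,4a,5,6,7-hexahydronaphthalen-2(1H)-one
Product: 16 (2S,4aS,5R,6S)-1,1,5,6-tetramethyl-5-vinyl-1,2,3,4,4a,5,6,7-octahydronaphthalen-2-ol
Conditions: LiBH(s-Bu)3, THF, −78 → 0 °C; then NaOH, H2O2
Reagents that add atoms: none
Why: Bulky trialkylborohydride reduction of a cyclohexanone; the reagent avoids the axial β trajectory and comes in equatorially from the α face, which should give the axial 3β (S) alcohol, as such hydrides do with 4,4-dimethyl-3-ketones of triterpenoids.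

**Step 10**
Reactants: 16 (2S,4aS,5R,6S)-1,1,5,6-tetramethyl-5-vinyl-1,2,3,4,4a,5,6,7-octahydronaphthalen-2-ol
Product: 17 triethylsilyl ether of 16
Conditions: Et3SiOTf, 2,6-lutidine, CH2Cl2, 0 °C
Reagents that add atoms: triethylsilyl trifluoromethanesulfonate CC[Si](CC)(CC)OS(=O)(=O)C(F)(F)F
Why: Silyl triflate protection reaches even this hindered axial alcohol, and it is needed because a free 3-OH beside C4 would be activated and dehydrated under the conditions of step 13.

**Step 11**
Reactants: 17 triethylsilyl ether of 16
Product: 19 (1R,2S,6S,8aR)-1,2,5,5-tetramethyl-6-(triethylsilyloxy)-1,2,3,5,6,7,8,8a-octahydronaphthalene-1-carbaldehyde, via vicinal diol 18 (not isolated)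
Conditions: OsO4 (2 mol %), NaIO4 (4 equiv), 2,6-lutidine (2 equiv), dioxane–H2O (3:1), rt
Reagents that add atoms: osmium tetroxide O=[Os](=O)(=O)=O; sodium periodate [Na+].[O-]I(=O)(=O)=O
Why: Lemieux–Johnson cleavage; the terminal vinyl group should be osmylated first because the C5=C6 alkene is screened on the α face by the axial C4 methyl group and on the β face by the axial C9 methyl group, and the aldehyde formed has no α-hydrogen to epimerise.

**Step 12**
Reactants: 19 (1R,2S,6S,8aR)-1,2,5,5-tetramethyl-6-(triethylsilyloxy)-1,2,3,5,6,7,8,8a-octahydronaphthalene-1-carbaldehyde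
Product: 20 [(1R,2S,6S,8aR)-1,2,5,5-tetramethyl-6-(triethylsilyloxy)-1,2,3,5,6,7,8,8a-octahydronaphthalen-1-yl]methanol
Conditions: NaBH4, MeOH–THF, 0 °C
Reagents that add atoms: none
Why: Borohydride reduction of an aldehyde, with no other reducible group present and no stereocentre formed.

**Step 13**
Reactants: 20 [(1R,2S,6S,8aR)-1,2,5,5-tetramethyl-6-(triethylsilyloxy)-1,2,3,5,6,7,8,8a-octahydronaphthalen-1-yl]methanol; 21 isofraxidin (7-hydroxy-6,8-dimethoxycoumarin)
Product: 22 3-O-triethylsilyl ether of the target
Conditions: PPh3, DIAD, THF (about 2 M), sonication, 40 °C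
Reagents that add atoms: none
Why: Mitsunobu etherification; the acidic 7-hydroxycoumarin protonates the betaine readily, 20 carries the only free hydroxyl, and high concentration speeds the slow SN2 step at neopentyl C11, a substitution known for ring-bound CH2OH groups on quaternary carbons of triterpenoids.

**Step 14**
Reactants: 22 3-O-triethylsilyl ether of the target
Product: 23 7-{[(1R,2S,6S,8aR)-6-hydroxy-1,2,5,5-tetramethyl-1,2,3,5,6,7,8,8a-octahydronaphthalen-1-yl]methoxy}-6,8-dimethoxy-2H-chromen-2-one
Conditions: HF·pyridine, pyridine, THF, 0 °C → rt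
Reagents that add atoms: none
Why: Fluoride-driven desilylation under buffered conditions, which should leave the lactone, the aryl ether and the C5=C6 alkene untouched and no stereocentre at risk.

**Compound list**
1 | propanal | CCC=O | starting material
2 | but-3-en-2-one (methyl vinyl ketone) | CC(=O)C=C | starting material
3 | (S)-2-methyl-5-oxohexanal | CC(=O)CC[C@@H](C=O)C | intermediate
4 | (S)-4-methylcyclohex-2-en-1-one | C1=CC(=O)CC[C@@H]1C | intermediate
5 | [(3R,4S)-3,4-dimethylcyclohex-1-en-1-yl]oxy(trimethyl)silane (trans) | C[C@H]1C=C(O[Si](C)(C)C)CC[C@@H]1C | intermediate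
6 | (S)-3,4-dimethylcyclohex-2-en-1-one | CC1=CC(=O)CC[C@@H]1C | intermediate
7 | (1-bromovinyl)trimethylsilane | C=C(Br)[Si](C)(C)C | starting material
8 | 1-(trimethylsilyl)vinylmagnesium bromide | C=C([Mg]Br)[Si](C)(C)C | intermediate
9 | 2-(trimethylsilyl)pent-1-en-3-ol (racemic) | C=C([Si](C)(C)C)C(O)CC | intermediate
10 | 2-(trimethylsilyl)pent-1-en-3-one | C=C([Si](C)(C)C)C(=O)CC | intermediate
11 | C5–C10 bromomagnesium enolate of (3R,4S)-3,4-dimethyl-3-vinylcyclohexanone | C=C[C@@]1(C)C=C(O[Mg]Br)CC[C@@H]1C | intermediate
12 | (2S,3R,4S)-3,4-dimethyl-2-[3-oxo-2-(trimethylsilyl)pentyl]-3-vinylcyclohexan-1-one (mixture at the silyl-bearing carbon) | C=C[C@@]1(C)[C@H](CC([Si](C)(C)C)C(=O)CC)C(=O)CC[C@@H]1C | intermediate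
13 | (2S,3R,4S)-3,4-dimethyl-2-(3-oxopentyl)-3-vinylcyclohexan-1-one | C=C[C@@]1(C)[C@H](CCC(=O)CC)C(=O)CC[C@@H]1C | intermediate
14 | (4aS,5R,6S)-1,5,6-trimethyl-5-vinyl-4,4a,5,6,7,8-hexahydronaphthalen-2(3H)-one (8β,9β-dimethyl, 9α-vinyl, 10α-H) | C=C[C@@]1(C)[C@@H]2CCC(=O)C(C)=C2CC[C@@H]1C | intermediate
15 | (4aS,5R,6S)-1,1,5,6-tetramethyl-5-vinyl-3,4,4a,5,6,7-hexahydronaphthalen-2(1H)-one | C=C[C@@]1(C)[C@@H]2CCC(=O)C(C)(C)C2=CC[C@@H]1C | intermediate
16 | (2S,4aS,5R,6S)-1,1,5,6-tetramethyl-5-vinyl-1,2,3,4,4a,5,6,7-octahydronaphthalen-2-ol (3β-OH) | C=C[C@@]1(C)[C@@H]2CC[C@H](O)C(C)(C)C2=CC[C@@H]1C | intermediate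
17 | triethylsilyl ether of 16 | C=C[C@@]1(C)[C@@H]2CC[C@H](O[Si](CC)(CC)CC)C(C)(C)C2=CC[C@@H]1C | intermediate
18 | 1,2-diol from the vinyl group of 17 (mixture at the new carbinol) | OCC(O)[C@@]1(C)[C@@H]2CC[C@H](O[Si](CC)(CC)CC)C(C)(C)C2=CC[C@@H]1C | intermediate
19 | (1R,2S,6S,8aR)-1,2,5,5-tetramethyl-6-(triethylsilyloxy)-1,2,3,5,6,7,8,8a-octahydronaphthalene-1-carbaldehyde | O=C[C@@]1(C)[C@@H]2CC[C@H](O[Si](CC)(CC)CC)C(C)(C)C2=CC[C@@H]1C | intermediate
20 | [(1R,2S,6S,8aR)-1,2,5,5-tetramethyl-6-(triethylsilyloxy)-1,2,3,5,6,7,8,8a-octahydronaphthalen-1-yl]methanol | OC[C@@]1(C)[C@@H]2CC[C@H](O[Si](CC)(CC)CC)C(C)(C)C2=CC[C@@H]1C | intermediate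
21 | isofraxidin (7-hydroxy-6,8-dimethoxy-2H-chromen-2-one) | COc1cc2ccc(=O)oc2c(OC)c1O | starting material
22 | 3-O-triethylsilyl ether of the target | COc1cc2ccc(=O)oc2c(OC)c1OC[C@@]1(C)[C@@H]2CC[C@H](O[Si](CC)(CC)CC)C(C)(C)C2=CC[C@@H]1C | intermediate
23 | 7-{[(1R,2S,6S,8aR)-6-hydroxy-1,2,5,5-tetramethyl-1,2,3,5,6,7,8,8a-octahydronaphthalen-1-yl]methoxy}-6,8-dimethoxy-2H-chromen-2-one | COc1cc2ccc(=O)oc2c(OC)c1OC[C@@]1(C)[C@@H]2CC[C@H](O)C(C)(C)C2=CC[C@@H]1C | target

**Totals**
Total steps: 14. Longest linear sequence: 12 (steps 1–4 and 7–14); steps 5 and 6 form a two-step side branch.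

**Steps most likely to fail**
1. Step 13. The SN2 displacement at neopentyl C11 may be so slow that the activated alcohol is used up by alkylation of the reduced azodicarboxylate, or 20 simply returns. The fallback sets out from 20 and replaces the redox condensation by a discrete sulfonate and a Williamson etherification. Tf2O and pyridine in CH2Cl2 at −78 → 0 °C should give the C11 trifluoromethanesulfonate of 20 F1. This is then heated with the caesium phenolate of 21 (Cs2CO3, DMF, 50 °C). The fallback comes back to the route at 22.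
2. Step 7. The enolate 11, flanked by quaternary C9, may add sluggishly to 10, which leaves room for proton transfer between enolates and for anionic polymerisation of the acceptor. The fallback sets out from 6 and separates the events under Lewis acid control. The same copper-mediated vinyl addition, run with Me3SiCl present, should give the isolable [(3R,4S)-3,4-dimethyl-3-vinylcyclohex-1-en-1-yl]oxy(trimethyl)silane F2. A Mukaiyama–Michael addition of F2 to commercial pent-1-en-3-one (BF3·OEt2, i-PrOH, CH2Cl2, −78 °C) comes back to the route at 13, now isolated, and NaOMe in MeOH closes 13 to 14.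
3. Step 9. Facial selectivity may be poor, because sp2 C5 removes one of the syn-axial hydrogens that normally disfavour axial attack, so equatorial delivery is less strongly preferred. The fallback sets out from 15 and replaces substrate control by catalyst control. It is a Corey–Bakshi–Shibata reduction with (R)-2-methyl-CBS-oxazaborolidine and catecholborane in toluene at −78 → −40 °C, a borane that leaves the vinyl group alone. The catalyst tells quaternary C4 from the C2 methylene and should deliver hydride to the α face. The fallback comes back to the route at 16 and makes no new compound.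

**Further compounds**
F1 | step 13 | [(1R,2S,6S,8aR)-1,2,5,5-tetramethyl-6-(triethylsilyloxy)-1,2,3,5,6,7,8,8a-octahydronaphthalen-1-yl]methyl trifluoromethanesulfonate | FC(F)(F)S(=O)(=O)OC[C@@]1(C)[C@@H]2CC[C@H](O[Si](CC)(CC)CC)C(C)(C)C2=CC[C@@H]1C
F2 | step 7 | [(3R,4S)-3,4-dimethyl-3-vinylcyclohex-1-en-1-yl]oxy(trimethyl)silane | C=C[C@@]1(C)C=C(O[Si](C)(C)C)CC[C@@H]1C
F0 | step 9 | none | none
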